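The pitfall in runs that differ in their scavenger charge is to read a trend into differences of the size of the scatter.

| flask | substrate | coupling partner | scavenger | free catalyst | remark | time |
|---|---|---|---|---|---|---|
| theta | 0.20 M | 1.2 equiv (fed, over 40 min) | 0.59 equiv | 0.065 mol% | run made earlier; the fed solution adds 0.50 times the starting volume |  |
| eta | 0.20 M | 1.2 equiv (fed, over 40 min) | 0.64 equiv | 0.065 mol% | run made earlier; the fed solution adds 0.50 times the starting volume |  |
| gamma | 0.20 M | 1.2 equiv (fed, over 40 min) | 0.84 equiv | 0.065 mol% | run made earlier; the fed solution adds 0.50 times the starting volume |  |
| east | 0.20 M | 1.20 equiv (fed, over 40 min) | 0.850 equiv | 0.065 mol% | the fed solution adds 0.50 times the starting volume | 40 min |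
| south-east | 0.20 M | 1.20 equiv (fed, over 40 min) | 0.650 equiv | 0.065 mol% | the fed solution adds 0.50 times the starting volume | 40 min |
| west | 0.20 M | 1.20 equiv (fed, over 40 min) | 0.500 equiv | 0.065 mol% | the fed solution adds 0.50 times the starting volume | 40 min |

- theta (time / min: substrate / %, product / %): 6.00: 97.5, 3.7; 12.0: 94.8, 5.1; 15.0: 91.3, 9.6; 25.0: 82.0, 16.1; 30.0: 79.0, 20.9
- eta (time / min: substrate / %, product / %): 2.50: 98.0, 0; 8.00: 97.5, 3.4; 12.0: 93.9, 5.9; 20.0: 88.6, 11.9; 30.0: 78.8, 20.7
- gamma (time / min: substrate / %, product / %): 2.50: 98.7, 1.0; 4.00: 99.3, 2.2; 8.00: 97.1, 4.2; 15.0: 92.0, 8.0; 30.0: 77.3, 22.5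

(each reading ± 1 percentage point)

- charges are per starting volume, the dose included; the dosed solution carries all of it
- the numbers in the tables scatter with a standard deviation of 1 percentage point

- part of the substrate that has reacted at the end, east
- part of the substrate that has reacted at the end, south-east
- part of the substrate that has reacted at the end, west
- what raising the equivalents of scavenger from its lowest to its highest value here does to the part of the substrate that has reacted (changes below 5 percentage points count as none) (it rises / it falls / no change)

Read across the rows. At 30.0 min, gamma, with the most scavenger, has 77.3% of its substrate left and theta 79.0%, so gamma lies lower by 1.7 points, on readings with a scatter of 1 point. At 15.0 min the order turns round: gamma reads 92.0% and theta 91.3%. A difference that changes sign is no trend, so the three runs are pooled as one flask.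

Now read down the columns. The pooled substrate left, L, is 91.7% at 15.0 min and 78.4% at 30.0 min, a loss of 13 points in 15.0 min. The dose is still running until 40 min, so this pace is frozen for the last 10.0 min, which costs 8.9 points more. That leaves 69.5% at 40 min, or 30.5% reacted.

The quantity to carry is the exposure E, the natural logarithm of charged over remaining substrate, which is the time integral of the pseudo-first-order constant of substrate loss. Here E is 0.364.

West lies outside the tested range. On the assumption of one scavenger per reacted substrate, the take-up is 30.5% of the substrate charge, and west carries 0.500 equiv. This reckoning therefore commits to 30.5% in east, south-east and west, with no change.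

The forecast, a little lower, gives 30%, 30% and 30% with the trend "no change", since the earlier runs “overlap within the scatter”.

The flasks give 30.2% in east, 30.1% in south-east and 30.1% in west, and the trend is "no change", a change of 0.062 points.

    substrate + free catalyst → catalyst intermediate A (k = 430 M⁻¹ min⁻¹)
    coupling partner + catalyst intermediate A → catalyst intermediate B (k = 440 M⁻¹ min⁻¹)
    catalyst intermediate B → released group + catalyst intermediate C (k = 68.0 min⁻¹)
    catalyst intermediate C ⇌ catalyst intermediate D (K = 0.920, k = 97.0 min⁻¹)
    catalyst intermediate D ⇌ free catalyst + product (K = 1.80 M, k = 560 min⁻¹)
    coupling partner + released group ⇌ idle adduct, settled at all times (K = 5.10 M⁻¹)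
    scavenger + released group → scavenged by-product (k = 6.40 M⁻¹ min⁻¹)

In east the difference in scavenger is not what sets the end value. Two things act together to hold east at 30.2%: the gradual adding of coupling partner is a part of it, since adding it at once gives 37.9%, and the hour of the reading is the largest single effect, since a reading ten times later gives >99.9%. Taking E as proportional to the loading of free catalyst, the neighbour flask, east with 0.16 mol% in place of 0.065 mol%, has an E of 0.895, which means 59.1% reacted. That neighbour flask gives 59.9%.

(The readings are calculated for substances that don't exist; the scatter is artificial.)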